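G is the product wanted, and Z is what G becomes in the last step.

    J → E (k1 = 0.087 min⁻¹)
    J ⇌ L (K2 = 2.2, k2 = 0.055 min⁻¹)
    L → X (k3 = 0.96 min⁻¹)
    E ⇌ Q (K4 = 3.8, k4 = 0.075 min⁻¹)
    Q ⇌ D (K5 = 0.52, k5 = 0.41 min⁻¹)
    Q ⇌ G (K6 = 2.4, k6 = 0.093 min⁻¹)
    Q ⇌ X (K7 = 0.20, k7 = 0.052 min⁻¹)
    G ⇌ Z (K8 = 13, k8 = 0.066 min⁻¹)

- south-west: J 0.035 M; a single well-mixed tank run continuously and read at steady state, 10 min in it on average
- north: J 0.035 M; time 10 min; a closed flask charged with all of it at once and left for 10 min

* the set-up with the highest share of G in all that became G or Z, at the outlet or at the end ("none" if the first two lie within 2 percentage points) (south-west / north / none)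
* share of G in all that became G or Z, at the outlet or at the end, south-west
* share of G in all that became G or Z, at the outlet or at the end, north

Follow one molecule of G and ask its chance at the fork to Z. Let kZ = 0.066 min⁻¹ be the forward constant of G → Z, and let w be the effective time a G molecule stands open to that step. Then Z/G = kZ·w, and the share of G (its selectivity against Z) is 1/(1 + kZ·w).

1. South-west: Z leaves the tank after 10 min on average and returns to G at kZ/13. The balance of Z gives w = 9.52 min, so the share is 61.4%. The path from L to X does not enter this ratio.

2. North, first pass: take the road J → E → Q → G, which has 3 steps. Early on, the feed to G grows as time squared, so the mean age of G is t/4. That gives w = 2.50 min and a share of 85.8%.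

3. Reforge the weak link, the squared law, which ignores losses along the road. Add the first-order constants leaving J, E and Q: S = 0.772 min⁻¹. To first order the age stretches by 1 + S·t/(4·5), a correction of 0.386.

4. Commit to the exposure of G, w = 3.46 min. North then gives 81.4%, and the better set-up is north.

The forecast names north, with 61.4% for south-west and 82% for north, on the ground that “G builds late through the E and X routes into Q”. My north figure stands a little below its figure.

The simulation gives north, with 61.4% for south-west and 82.9% for north.

In north, the step E ⇌ Q taken by itself relaxes E and Q with a half-life of 7.32 min against a run of 10 min, and at 10.0 min E holds 31.4% of the J charged while G holds 5.53%. The exposure read back from the north result is 3.13 min, against the 3.46 min committed to for north and the 9.52 min reckoned for south-west.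

Now take north read at 15 min. The same steps give w = 5.92 min and a share of 71.9%; the computed share is 74.1%.

The numbers of this flask come from no measurement; the flask was simulated.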